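**The task.** You face 3 questions on 2 flasks, and one division of 2 rates serves them.

in all of them: protic impurity 0.0400 M; initiator 9.2 mM; time 10 h

| run | free monomer |
|---|---|
| cedar | 0.40 M |
| larch | 1.2 M |

- which of the two ends with the longer chains by the average number of monomer units in a chain (living and dead chains, two that joined counted as one) ("neither" if they lie within 10%) (cedar / larch / neither)
- average number of monomer units in a chain (living and dead chains, two that joined counted as one) at the end, cedar
- average number of monomer units in a chain (living and dead chains, two that joined counted as one) at the end, larch

- where a step has two of a species, its rate is k times that concentration squared, and two are used at each turn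
- the average divides the monomer in chains by the number of chains, living and dead together; two radicals that join make one chain
- run time (cedar): 10 h

    initiator → 2 initiating radical (k1 = 0.0028 h⁻¹)
    free monomer + initiating radical → growing radical + monomer in chains (k2 = 2.5 × 10⁵ L mol⁻¹ s⁻¹)
    free monomer + growing radical → monomer in chains + growing radical, rate k3*[growing radical]*[free monomer] (k3 = 2.0 × 10⁷ L mol⁻¹ h⁻¹)
    2 growing radical → dead chain (k4 = 4 × 10⁸ L mol⁻¹ s⁻¹)
    protic impurity + free monomer → quenched substrate (k5 = 1.9 L mol⁻¹ h⁻¹)

**Bench rule.** At the bench you would say that, with the initiator held, chain length follows the monomer charge, so larch should carry 3.00 times the length of cedar. To give that a size, note that the initiator's half-life of 10 d is longer than the run, so it feeds radicals at a steady pace, and setting that supply equal to the loss by pairing (the steady state) puts [growing radical] near 4.23 × 10⁻⁹ M in both flasks. The growing radicals together then take free monomer with a first-order constant of 0.0846 h⁻¹, while each initiator lost closes one chain, since its 2 radicals end up joined. Dividing the rate of addition by the rate of closing removes time and leaves 3280 L mol⁻¹, which I call the chain yield: multiplied by [free monomer], it is the number of monomer units added per chain closed, the instantaneous degree of polymerisation.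

**The border.** The bench rule stops where the monomer charged is not the monomer the chains get. The protic impurity takes monomer one for one, and it amounts to 10.0% of the charge in cedar but 3.33% in larch. In cedar its clock of 0.760 h⁻¹ runs faster than the monomer's, so I subtract its share at the outset. The remaining monomer then falls during the run, averaging 0.675 of its opening value. My reckoning gives 798 units for cedar and 2570 for larch, so larch has the longer chains.

**The forecast.** The forecast names larch, with 816 for cedar and 2600 for larch, on the grounds that “each initiator gives one dead chain after pairwise termination”. Its cedar figure stands a little above mine.

**The result.** The flasks give 817 in cedar and 2600 in larch, so larch has the longer chains, and the forecast stands.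

**Why larch.** Larch's chains are longer than cedar's because of its larger charge of free monomer: given cedar's charge, the length reads 817. Read back from cedar, the chain yield is 3370 L mol⁻¹, beside the 3280 L mol⁻¹ reckoned beforehand. For the neighbour, cedar with 0.68 M of free monomer, the chain yield gives 1420 units, and that flask gives 1440.

The rate constants are invented; the rest is arithmetic.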